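The runs were computed from invented constants; noise was put on by code.

In a one-step world whose reagents hold their level, target climbs in proportion to time and warmth only steepens the line. We test that picture on two earlier runs before judging two new flasks, north-east and east.

| flask | starting material | second substrate | capture agent | free catalyst | temperature | remark | time |
|---|---|---|---|---|---|---|---|
| cedar | 0.20 M | 0.065 M (fed, over 2.0 min) | 4 mM | 9 mM | −2 °C | run made earlier; the fed solution adds 0.25 times the starting volume |  |
| oak | 0.20 M | 0.11 M (fed, over 2.0 min) | 4 mM | 9 mM | 14 °C | run made earlier; the fed solution adds 0.25 times the starting volume |  |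
| north-east | 0.20 M | 0.100 M (fed, over 2.0 min) | 4.00 mM | 9.0 mM |  | at −10 °C until 2.0 min, from then on at 20 °C; the fed solution adds 0.25 times the starting volume | 8.0 min |
| east | 0.20 M | 0.150 M (fed, over 1.0 min) | 4.00 mM | 9.0 mM |  | at −10 °C throughout; the fed solution adds 0.25 times the starting volume | 8.0 min |

| run | time / min | target / % | starting material / % |
|---|---|---|---|
| cedar | 0.667 | 2.1 | 96.0 |
| cedar | 1.33 | 3.3 | 93.8 |
| cedar | 2.50 | 6.3 | 91.4 |
| cedar | 4.00 | 8.4 | 89.4 |
| cedar | 8.00 | 13.1 | 83.5 |
| oak | 0.200 | 2.8 | 95.3 |
| oak | 0.667 | 6.9 | 90.3 |
| oak | 1.33 | 10.7 | 86.4 |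
| oak | 2.00 | 13.7 | 83.0 |
| oak | 2.50 | 15.2 | 81.2 |

(each reading ± 0.3 percentage points)

- amounts are per litre of the starting volume; all of the dose is in the solution fed
- the numbers in the tables scatter with a standard deviation of 0.3 percentage points
- a reading or a percentage of target counts all its forms, free or not

- which one finishes higher in amount of target, in percent of the starting material charged ("neither" within 2 percentage points) (north-east / east / neither)
- amount of target at the end, in percent of the starting material charged, north-east
- amount of target at the end, in percent of the starting material charged, east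

First, does the line stay straight? Let q be the gain of one stretch of time divided by the gain of the stretch before it. Cedar gives 0.560 over stretches of 4.00 min, and oak gives 0.789 over about 0.670 min. So the line bends. If q holds, the gains form a geometric series with a finite sum. We call that ceiling the reach N, counted as target per catalyst charged (a turnover number). Cedar reads 4.24 and oak 5.54. The oak reading is loose, since it rests on a difference of 0.8 percentage points between two gains, with a scatter of 0.3 points.

Second, what does warmth do? Let the fade be λ = −ln(q) per stretch length: cedar 0.145 min⁻¹, oak 0.353 min⁻¹. Between the two runs, which differ in second substrate as well as in temperature, log10 λ rises by 0.386 and log10 N by 0.116, so, if we lay the change on temperature, warmth speeds the fade more than it lifts the reach. Continuing both lines in the logarithms, the warm reach at 20 °C is 6.13, with fade 0.492 min⁻¹. At −10 °C the same lines give a reach of 3.70 and a fade of 0.0931 min⁻¹.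

Third, how much of its reach does each flask use? We assume the second substrate's charge adds no term. For east, cold throughout, we reckon 8.76 %. In the same reckoning north-east keeps 83.0 % of its reach open through the cold start, then uses nearly all of that when warm, which gives 24.5 %. So we expect north-east to finish higher than east.

The forecast also names north-east, with 33 % for north-east and 8 % for east, reading the bend as something that “looks like product inhibition”. Our reckoning parts from it mainly on north-east.

The flask gives north-east: 23.7 % for north-east and 6.63 % for east.

    starting material + free catalyst ⇌ catalyst intermediate A (K = 3.70 M⁻¹, k = 0.310 M⁻¹ s⁻¹, Ea = 36.0 kJ mol⁻¹, ΔH = 3.00 kJ mol⁻¹)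
    catalyst intermediate A → free catalyst + target (k = 0.0170 s⁻¹, Ea = 65.0 kJ mol⁻¹)
    second substrate + free catalyst ⇌ catalyst intermediate B (K = 31.0 M⁻¹, k = 0.260 M⁻¹ s⁻¹, Ea = 43.0 kJ mol⁻¹, ΔH = −42.0 kJ mol⁻¹)
    catalyst intermediate B → free catalyst + second product (k = 0.120 s⁻¹, Ea = 70.0 kJ mol⁻¹)
    catalyst intermediate A + capture agent → trapped intermediate (k = 3.70 M⁻¹ s⁻¹, Ea = 43.0 kJ mol⁻¹)
    catalyst intermediate A → spent catalyst (k = 7.60 × 10⁻⁴ s⁻¹, Ea = 82.0 kJ mol⁻¹)
    free catalyst + target ⇌ idle complex, settled at all times (K = 2.50 M⁻¹, ΔH = 45.0 kJ mol⁻¹)
    (constants at −10 °C)

North-east's 23.7 % is 5.28 turnovers, a share 86.0 % of the warm reach. At 8.00 min that flask holds 3.59 % of its catalyst free, 43.2 % as trapped intermediate, 49.5 % as spent catalyst and 3.75 % in its other forms. The neighbouring flask is north-east charged with 0.023 M of free catalyst. The same share of the same reach gives it 60.7 %, and that flask ends at 61.3 %.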